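**Retrosynthetic overview**

1. Target 20 ⇐ 19 by one neutral hydrogenolysis; the labile lactol carbon travels as the (R)-acetal of (S)-1-phenylethanol, the phenol and the CH2OH as benzyl ethers.
2. 19 ⇐ 16 + CO2 (key step): a CO2 unit is stitched between the ring A C–I carbon and the ring B C–Br carbon, which closes the central seven-membered lactone ring last.
3. Enabling feature: the two carbons to be bridged are the two arene carbons ortho to the diaryl-ether oxygen (ring A: between C–CH3 and C–O; ring B: between C–O and C–CH3, para to the phthalide C=O). The ether holds them 1,5 to each other, so a ring A carboxylate reaches the ring B carbon and the seven-atom ring (C–C–O–C–C plus C(=O)–O) can close.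
4. 16 ⇐ 14 by CHO → CH2OH and double benzylation; 14 ⇐ 13 by separation and acid recycling of the acetal epimers; 13 ⇐ 8 + 12 by SNAr (diaryl ether).
5. 8 ⇐ aldehyde 1 (ortho-lithiation/CO2 closes the five-membered lactol-lactone ring first; then Br, demethylation, acetal); 12 ⇐ anisole 9 (ortho-formylation, iodination).

Key step: step 11

Remark: the stereocentre is a hemiacetal carbon that epimerises by ring–chain tautomerism in protic, acidic or basic media. It is therefore fixed as an acetal, the diastereomers are separated in step 8, and the free lactol is released only in the last step under neutral aprotic conditions. Compounds 1, 7 and 9 are taken as commercial.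

**Route**

Step 1
Reactants: 1 2,5-dimethoxy-4-methylbenzaldehyde
Product: 4 rac-3-hydroxy-4,7-dimethoxy-6-methyl-2-benzofuran-1(3H)-one, via lithium α-amino alkoxide 2 (not isolated), via 6-lithio α-amino alkoxide 3 (not isolated)
Conditions: LiN(Me)CH2CH2NMe2 (from the diamine and n-BuLi), THF, −20 °C; n-BuLi (3 equiv), −20 °C; CO2, −78 °C → rt; 2 M HCl
Reagents that add atoms: carbon dioxide, O=C=O
Why: α-Amino alkoxide-directed ortho-lithiation (the lithium amide adds to the aldehyde, masks it and, together with the 5-OMe group, directs n-BuLi to C-6), CO2 trapping and acid hydrolysis give the 2-formylbenzoic acid, which closes to the hydroxyphthalide; the lactol carbon forms racemic here and is resolved later.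

Step 2
Reactants: 4 rac-3-hydroxy-4,7-dimethoxy-6-methyl-2-benzofuran-1(3H)-one
Product: 5 rac-5-bromo-3-hydroxy-4,7-dimethoxy-6-methyl-2-benzofuran-1(3H)-one
Conditions: NBS, TFA/MeCN, 0 °C → rt, dark
Reagents that add atoms: N-bromosuccinimide, O=C1CCC(=O)N1Br
Why: Electrophilic aromatic bromination can only occur at C-5, the single unsubstituted ring position, which is activated by the ortho methoxy and methyl groups, while the acidic medium in the dark suppresses radical benzylic bromination.

Step 3
Reactants: 5 rac-5-bromo-3-hydroxy-4,7-dimethoxy-6-methyl-2-benzofuran-1(3H)-one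
Product: 6 rac-5-bromo-3,4,7-trihydroxy-6-methyl-2-benzofuran-1(3H)-one
Conditions: BBr3 (4 equiv), CH2Cl2, −78 °C → rt; H2O
Reagents that add atoms: none
Why: Boron tribromide ether cleavage (O-complexation, then SN2 attack of bromide on methyl) frees both phenols; the lactone and the aryl bromide are inert and any borate at the lactol oxygen is hydrolysed on work-up.

Step 4
Reactants: 6 rac-5-bromo-3,4,7-trihydroxy-6-methyl-2-benzofuran-1(3H)-one; 7 (S)-1-phenylethanol
Product: 8 5-bromo-4,7-dihydroxy-6-methyl-3-[(1S)-1-phenylethoxy]-2-benzofuran-1(3H)-one (both C-3 epimers)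
Conditions: CSA (10 mol%), 7 (3 equiv), 1,2-dichloroethane, 4 Å MS, 60 °C
Reagents that add atoms: none
Why: Acid-catalysed pseudo-ester formation (Fischer-type acetalisation of a hydroxyphthalide) uses the alcohol oxygen as nucleophile, so the auxiliary keeps its S configuration; the acetal carbon should form as an equilibrating mixture of both epimers, which is resolved in step 8.

Step 5
Reactants: 9 3-fluoro-5-methylanisole
Product: 11 2-fluoro-6-methoxy-4-methylbenzaldehyde, via 2-lithio-3-fluoro-5-methylanisole 10 (not isolated)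
Conditions: n-BuLi, THF, −78 °C; DMF, −78 → 0 °C; 1 M HCl
Reagents that add atoms: N,N-dimethylformamide, CN(C)C=O
Why: Directed ortho-metalation at the most acidic C–H, flanked by F and OMe, followed by formylation of the aryllithium with DMF.

Step 6
Reactants: 11 2-fluoro-6-methoxy-4-methylbenzaldehyde
Product: 12 2-fluoro-3-iodo-6-methoxy-4-methylbenzaldehyde
Conditions: NIS, TFA, rt
Reagents that add atoms: N-iodosuccinimide, O=C1CCC(=O)N1I
Why: Electrophilic aromatic iodination should go para to the methoxy group (C-3, between the small F and CH3, meta to CHO), the site favoured electronically and sterically over the position ortho to OMe.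

Step 7
Reactants: 8 5-bromo-4,7-dihydroxy-6-methyl-3-[(1S)-1-phenylethoxy]-2-benzofuran-1(3H)-one (both C-3 epimers); 12 2-fluoro-3-iodo-6-methoxy-4-methylbenzaldehyde
Product: 13 2-{[5-bromo-7-hydroxy-6-methyl-1-oxo-3-[(1S)-1-phenylethoxy]-1,3-dihydro-2-benzofuran-4-yl]oxy}-3-iodo-6-methoxy-4-methylbenzaldehyde (both C-3 epimers)
Conditions: K2CO3 (2.5 equiv), degassed DMF, 60–80 °C, Ar
Reagents that add atoms: none
Why: Nucleophilic aromatic substitution of the fluoride, activated by the ortho formyl and ortho iodo groups, by the 4-phenoxide (the 7-OH is chelated to the lactone carbonyl and should not react); the 4-phenoxide, ortho to the acetal carbon, can scramble C-3 by reversible ortho-quinone-methide ring opening, so the diaryl ether is taken on as the epimer mixture and resolved only after this oxygen has become an aryl ether.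

Step 8
Reactants: 13 2-{[5-bromo-7-hydroxy-6-methyl-1-oxo-3-[(1S)-1-phenylethoxy]-1,3-dihydro-2-benzofuran-4-yl]oxy}-3-iodo-6-methoxy-4-methylbenzaldehyde (both C-3 epimers)
Product: 14 2-{[(3R)-5-bromo-7-hydroxy-6-methyl-1-oxo-3-[(1S)-1-phenylethoxy]-1,3-dihydro-2-benzofuran-4-yl]oxy}-3-iodo-6-methoxy-4-methylbenzaldehyde
Conditions: SiO2 chromatography (or fractional crystallisation) isolates the (3R) epimer; the (3S)-rich remainder of 13: CSA (5 mol%), 1,2-dichloroethane, 4 Å MS, 45 °C, then chromatographed again (repeated as needed)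
Reagents that add atoms: none
Why: The two C-3 epimers are diastereomers because of the fixed S centre of the auxiliary and should separate on silica, and acid-catalysed epimerisation of the pseudo-ester acetal (reversible lactone opening to the aryl-stabilised alkoxycarbenium ion and re-closure, which does not touch the auxiliary carbon) returns the unwanted epimer to the equilibrium mixture, so that this recycling resolution fixes the future lactol carbon as 3R; the configuration would be assigned by X-ray or NOE analysis.

Step 9
Reactants: 14 2-{[(3R)-5-bromo-7-hydroxy-6-methyl-1-oxo-3-[(1S)-1-phenylethoxy]-1,3-dihydro-2-benzofuran-4-yl]oxy}-3-iodo-6-methoxy-4-methylbenzaldehyde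
Product: 15 (3R)-5-bromo-7-hydroxy-4-[2-(hydroxymethyl)-6-iodo-3-methoxy-5-methylphenoxy]-6-methyl-3-[(1S)-1-phenylethoxy]-2-benzofuran-1(3H)-one
Conditions: NaBH4, THF/i-PrOH (10:1), −10 → 0 °C; pH 7 phosphate buffer
Reagents that add atoms: none
Why: Chemoselective borohydride reduction of the aryl aldehyde, which is far more electrophilic than the hindered pseudo-ester lactone; no acid and no nucleophilic alkoxide solvent is present and the 4-oxygen is now an aryl ether, so C-3 keeps its configuration.

Step 10
Reactants: 15 (3R)-5-bromo-7-hydroxy-4-[2-(hydroxymethyl)-6-iodo-3-methoxy-5-methylphenoxy]-6-methyl-3-[(1S)-1-phenylethoxy]-2-benzofuran-1(3H)-one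
Product: 16 (3R)-7-(benzyloxy)-4-{2-[(benzyloxy)methyl]-6-iodo-3-methoxy-5-methylphenoxy}-5-bromo-6-methyl-3-[(1S)-1-phenylethoxy]-2-benzofuran-1(3H)-one
Conditions: NaH (2.4 equiv), BnBr (2.6 equiv), n-Bu4NI (cat.), DMF, 0 °C → rt
Reagents that add atoms: benzyl bromide, BrCc1ccccc1
Why: Williamson etherification of the sodium phenoxide and of the primary alkoxide in one operation; the acetal carbon has no acid-mediated or phenoxide-assisted ionisation path under these conditions (the 7-phenoxide is meta to the carbon that bears C-3) and keeps its configuration.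

Step 11
Reactants: 16 (3R)-7-(benzyloxy)-4-{2-[(benzyloxy)methyl]-6-iodo-3-methoxy-5-methylphenoxy}-5-bromo-6-methyl-3-[(1S)-1-phenylethoxy]-2-benzofuran-1(3H)-one
Product: 19 O,O′-dibenzyl-O″-[(S)-1-phenylethyl]-protected target depsidone (3R acetal), via arylmagnesium chloride 17 (not isolated), via chloromagnesium carboxylate 18 (not isolated)
Conditions: i-PrMgCl·LiCl (1.1 equiv), THF, −40 °C; CO2 (1 atm), −40 °C → rt; volatiles removed; CuI (10 mol%), 1,10-phenanthroline (20 mol%), DMF, 110 °C
Reagents that add atoms: carbon dioxide, O=C=O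
Why: Iodine–magnesium exchange should occur only at the ring A C–I bond (aryl iodides exchange several orders of magnitude faster than aryl bromides, and the flanking aryloxy oxygen assists); arylmagnesium 17 then inserts CO2 to give carboxylate 18 (new aryl–C(=O) bond), and after the solvent switch the copper(I) carboxylate undergoes intramolecular oxidative addition into the ring B C–Br bond and C–O reductive elimination (new O–aryl bond). The closest known reaction types are the carboxylation of functionalised aryl Grignard reagents with CO2 and the Ullmann-type copper-catalysed O-arylation of carboxylates by a tethered aryl halide, as used for lactones from 2′-halobiaryl-2-carboxylates. The seven-membered 1,4-dioxepin-5-one ring (ether O, two ring A carbons, carbonyl C, ester O, two ring B carbons) closes by intramolecular C(sp2)–O coupling, the carboxylate oxygen bonding to the ring B carbon while the C–Br bond that is broken lies outside the new ring (7-exo-type closure). No new stereocentre is formed, and the 3R acetal is left alone because no Brønsted acid is present. The step needs I-over-Br selectivity, tolerance of the lactone and O-arylation ahead of decarboxylation or ester formation with i-PrI; these are secured by the halogen difference, the low exchange temperature with the peri-hindered pseudo-ester carbonyl, removal of i-PrI before heating, and by both reacting carbons lying ortho to the ether oxygen with the C–Br bond para to the phthalide carbonyl.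

Step 12
Reactants: 19 O,O′-dibenzyl-O″-[(S)-1-phenylethyl]-protected target depsidone (3R acetal)
Product: 20 target depsidone CNP0367167.1 (lactol carbon R)
Conditions: H2 (1 atm), Pd(OH)2/C, EtOAc, rt; filtered and concentrated cold
Reagents that add atoms: none
Why: Heterogeneous hydrogenolysis cleaves the three benzylic C–O bonds at unhindered phenyl rings (aryl benzyl ether, alkyl benzyl ether, O–CH(CH3)Ph of the auxiliary), whereas the benzylic C–O bonds at the penta- and hexa-substituted rings A and B cannot adsorb flat on palladium; because the O–auxiliary bond and not a bond to the lactol carbon is broken, under neutral aprotic conditions, the R configuration fixed in step 8 is retained.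

**Compound list**

1 | 2,5-dimethoxy-4-methylbenzaldehyde | COc1cc(C)c(OC)cc1C=O | starting material
2 | lithium α-amino alkoxide of 1 (adduct with lithium N,N,N′-trimethylethylenediamide) | COc1cc(C)c(OC)cc1C(O[Li])N(C)CCN(C)C | intermediate
3 | 6-lithio derivative of 2 | COc1cc(C)c(OC)c([Li])c1C(O[Li])N(C)CCN(C)C | intermediate
4 | rac-3-hydroxy-4,7-dimethoxy-6-methyl-2-benzofuran-1(3H)-one | COc1cc(C)c(OC)c2c1C(O)OC2=O | intermediate
5 | rac-5-bromo-3-hydroxy-4,7-dimethoxy-6-methyl-2-benzofuran-1(3H)-one | COc1c(Br)c(C)c(OC)c2c1C(O)OC2=O | intermediate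
6 | rac-5-bromo-3,4,7-trihydroxy-6-methyl-2-benzofuran-1(3H)-one | Oc1c(Br)c(C)c(O)c2c1C(O)OC2=O | intermediate
7 | (S)-1-phenylethanol | C[C@H](O)c1ccccc1 | starting material
8 | 5-bromo-4,7-dihydroxy-6-methyl-3-[(1S)-1-phenylethoxy]-2-benzofuran-1(3H)-one, mixture of C-3 epimers | Oc1c(Br)c(C)c(O)c2c1C(O[C@@H](C)c3ccccc3)OC2=O | intermediate
9 | 3-fluoro-5-methylanisole (1-fluoro-3-methoxy-5-methylbenzene) | COc1cc(C)cc(F)c1 | starting material
10 | 2-lithio-3-fluoro-5-methylanisole | COc1cc(C)cc(F)c1[Li] | intermediate
11 | 2-fluoro-6-methoxy-4-methylbenzaldehyde | COc1cc(C)cc(F)c1C=O | intermediate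
12 | 2-fluoro-3-iodo-6-methoxy-4-methylbenzaldehyde | COc1cc(C)c(I)c(F)c1C=O | intermediate
13 | 2-{[5-bromo-7-hydroxy-6-methyl-1-oxo-3-[(1S)-1-phenylethoxy]-1,3-dihydro-2-benzofuran-4-yl]oxy}-3-iodo-6-methoxy-4-methylbenzaldehyde, mixture of C-3 epimers | COc1cc(C)c(I)c(Oc2c(Br)c(C)c(O)c3c2C(O[C@@H](C)c4ccccc4)OC3=O)c1C=O | intermediate
14 | 2-{[(3R)-5-bromo-7-hydroxy-6-methyl-1-oxo-3-[(1S)-1-phenylethoxy]-1,3-dihydro-2-benzofuran-4-yl]oxy}-3-iodo-6-methoxy-4-methylbenzaldehyde (single 3R epimer) | COc1cc(C)c(I)c(Oc2c(Br)c(C)c(O)c3c2[C@H](O[C@@H](C)c4ccccc4)OC3=O)c1C=O | intermediate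
15 | (3R)-5-bromo-7-hydroxy-4-[2-(hydroxymethyl)-6-iodo-3-methoxy-5-methylphenoxy]-6-methyl-3-[(1S)-1-phenylethoxy]-2-benzofuran-1(3H)-one | COc1cc(C)c(I)c(Oc2c(Br)c(C)c(O)c3c2[C@H](O[C@@H](C)c4ccccc4)OC3=O)c1CO | intermediate
16 | (3R)-7-(benzyloxy)-4-{2-[(benzyloxy)methyl]-6-iodo-3-methoxy-5-methylphenoxy}-5-bromo-6-methyl-3-[(1S)-1-phenylethoxy]-2-benzofuran-1(3H)-one | COc1cc(C)c(I)c(Oc2c(Br)c(C)c(OCc5ccccc5)c3c2[C@H](O[C@@H](C)c4ccccc4)OC3=O)c1COCc1ccccc1 | intermediate
17 | arylmagnesium chloride from 16 (MgCl in place of I) | COc1cc(C)c([Mg]Cl)c(Oc2c(Br)c(C)c(OCc5ccccc5)c3c2[C@H](O[C@@H](C)c4ccccc4)OC3=O)c1COCc1ccccc1 | intermediate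
18 | chloromagnesium carboxylate from 17 (CO2MgCl in place of I) | COc1cc(C)c(C(=O)O[Mg]Cl)c(Oc2c(Br)c(C)c(OCc5ccccc5)c3c2[C@H](O[C@@H](C)c4ccccc4)OC3=O)c1COCc1ccccc1 | intermediate
19 | protected depsidone: the target with benzyl on the phenol oxygen, benzyl on the CH2OH oxygen and (S)-1-phenylethyl on the lactol oxygen (acetal carbon R) | COc1cc(C)c2c(c1COCc5ccccc5)Oc1c(c(C)c(OCc6ccccc6)c3c1[C@H](O[C@@H](C)c4ccccc4)OC3=O)OC2=O | intermediate
20 | target depsidone CNP0367167.1: ring A with OMe, CH3 and CH2OH, seven-membered lactone, ring B with CH3, OH and the fused 3-hydroxyphthalide (lactol carbon R) | COc1cc(C)c2c(c1CO)Oc1c(c(C)c(O)c3c1[C@H](O)OC3=O)OC2=O | target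

**Summary**

Total step count: 12. Longest linear sequence: 10 steps (steps 1, 2, 3, 4, 7, 8, 9, 10, 11, 12).

**Steps most likely to fail**

1. Step 11. The copper-mediated C–O closure may be too slow at the doubly ortho-substituted C–Br bond, so that protodecarboxylation or hydrodebromination takes over. The arylmagnesium may also attack the neighbouring pseudo-ester before CO2 arrives, and magnesium salts at 110 °C may erode the acetal configuration. The fallback sets out from 16 and comes back at 19. Only the exchange and carboxylation are run at −40 °C, and a cold aqueous citric acid quench gives the bromo carboxylic acid F1. The seven-membered lactone is then closed at room temperature by nickel/photoredox carboxylate O-arylation (NiBr2·glyme/dtbbpy cat., Ir(ppy)3 cat., Cs2CO3, DMF, blue LEDs), which gives 19.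

2. Step 7. Both partners are di-ortho-substituted, so the substitution may need a temperature at which the phenoxide opens the neighbouring pseudo-ester (loss of the auxiliary) or the hydroquinone is oxidised. The fallback sets out from 11 and comes back at 13. Nitration of 11 para to the methoxy group (KNO3, H2SO4, 0 °C) gives 2-fluoro-6-methoxy-4-methyl-3-nitrobenzaldehyde F2. Its fluoride, now flanked by nitro and formyl groups, should be displaced by the 4-phenoxide of 8 at 0 °C to rt (K2CO3, DMF), which gives the nitro diaryl ether F3 as both C-3 epimers. Chemoselective nitro reduction (Fe, NH4Cl, EtOH/H2O) gives the aniline F4, again as both C-3 epimers. A non-aqueous Sandmeyer-type iodination (t-BuONO, excess I2, MeCN) then gives 13, which enters the resolution of step 8; any epimerisation on the way is therefore harmless.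

3. Step 12. Over-reduction may occur: the dibenzylic ether on ring A may cleave on the arene side (CH3 instead of CH2OH), or the slow secondary benzylic auxiliary may force long exposure with reduction or epimerisation of the lactol. The fallback sets out from 15 and comes back at 20. The primary alcohol is silylated (TBSCl, imidazole, DMF) to the silyl ether F5 and the phenol is benzylated (BnBr, K2CO3, DMF) to the benzyl ether F6. The key step is run on F6 as in step 11 to give the silyl-protected depsidone F7. HF·pyridine (THF, 0 °C) gives the hydroxymethyl depsidone F8. Hydrogenolysis (H2, Pd(OH)2/C, EtOAc) then has to cleave only the aryl benzyl ether and the auxiliary, and gives 20.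

**Further compounds**

F1 | step 11 | 2-{[(3R)-7-(benzyloxy)-5-bromo-6-methyl-1-oxo-3-[(1S)-1-phenylethoxy]-1,3-dihydro-2-benzofuran-4-yl]oxy}-3-[(benzyloxy)methyl]-4-methoxy-6-methylbenzoic acid | COc1cc(C)c(C(=O)O)c(Oc2c(Br)c(C)c(OCc5ccccc5)c3c2[C@H](O[C@@H](C)c4ccccc4)OC3=O)c1COCc1ccccc1
F2 | step 7 | 2-fluoro-6-methoxy-4-methyl-3-nitrobenzaldehyde | COc1cc(C)c([N+](=O)[O-])c(F)c1C=O
F3 | step 7 | 2-{[5-bromo-7-hydroxy-6-methyl-1-oxo-3-[(1S)-1-phenylethoxy]-1,3-dihydro-2-benzofuran-4-yl]oxy}-6-methoxy-4-methyl-3-nitrobenzaldehyde, mixture of C-3 epimers | COc1cc(C)c([N+](=O)[O-])c(Oc2c(Br)c(C)c(O)c3c2C(O[C@@H](C)c4ccccc4)OC3=O)c1C=O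
F4 | step 7 | 3-amino-2-{[5-bromo-7-hydroxy-6-methyl-1-oxo-3-[(1S)-1-phenylethoxy]-1,3-dihydro-2-benzofuran-4-yl]oxy}-6-methoxy-4-methylbenzaldehyde, mixture of C-3 epimers | COc1cc(C)c(N)c(Oc2c(Br)c(C)c(O)c3c2C(O[C@@H](C)c4ccccc4)OC3=O)c1C=O
F5 | step 12 | tert-butyldimethylsilyl ether of 15 at the CH2OH group | COc1cc(C)c(I)c(Oc2c(Br)c(C)c(O)c3c2[C@H](O[C@@H](C)c4ccccc4)OC3=O)c1CO[Si](C)(C)C(C)(C)C
F6 | step 12 | 7-O-benzyl ether of F5 | COc1cc(C)c(I)c(Oc2c(Br)c(C)c(OCc5ccccc5)c3c2[C@H](O[C@@H](C)c4ccccc4)OC3=O)c1CO[Si](C)(C)C(C)(C)C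
F7 | step 12 | depsidone from F6: the target with benzyl on the phenol oxygen, TBS on the CH2OH oxygen and (S)-1-phenylethyl on the lactol oxygen | COc1cc(C)c2c(c1CO[Si](C)(C)C(C)(C)C)Oc1c(c(C)c(OCc6ccccc6)c3c1[C@H](O[C@@H](C)c4ccccc4)OC3=O)OC2=O
F8 | step 12 | depsidone from F7 with free CH2OH: the target with benzyl on the phenol oxygen and (S)-1-phenylethyl on the lactol oxygen | COc1cc(C)c2c(c1CO)Oc1c(c(C)c(OCc6ccccc6)c3c1[C@H](O[C@@H](C)c4ccccc4)OC3=O)OC2=O
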